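**Retrosynthetic overview**
1. The target is read as epicatechin-(4β→8)-epifisetinidol-(4β→8)-catechin. The last C–C bond made is top C4–middle C8, from an epicatechin C4 cation (4-acetal, C8 capped with bromine) and a C8 arylzinc of the middle unit; its bromine handle is placed by ortho-lithiation at the indanone stage, before any benzyl ether is present.
2. Ring C of the middle unit is taken apart at C2–aryl (arylzinc addition to the lactol-acetate oxocarbenium ion, 2,3-cis) and at C3–O (enolate hydroxylation trans to the C4 aryl group), back to a 4-aryl-3,4-dihydrocoumarin.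
3. The strategy rests on the middle flavan unit: its O1–C8a aryl ether bond and its C4 methine, which joins C4a of its ring A to C8 of the catechin unit, are those of a 3-aryl-6-oxyindan-1-one with an oxygen put into the C1–C7a bond. A Baeyer–Villiger oxidation makes O1–C8a and enlarges the five-membered carbocycle to six-membered ring C.
4. The indanone comes from a rhodium-catalysed asymmetric conjugate addition of the catechin C8 boronic acid to 6-(benzyloxy)-7-bromoindenone, which sets middle C4. A chlorine at C6 of the catechin unit leaves its phloroglucinol ring without a free position towards peracid and cations.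
5. Ring order: the rings of the top and bottom units come from epicatechin and catechin, ring A of the middle unit from 6-hydroxyindan-1-one, its ring B from 4-bromocatechol. Ring C of the middle unit is the only ring formed (step 13). One hydrogenolysis removes all benzyl groups and the two remaining halogens.

Key step: step 13

Assumption: the sense of induction of the chiral diene in step 12 is not derived here; the antipode that gives the 3R product in a test reaction is used, and (S,S) is written as a placeholder.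

**Route**

Step 1
Reactants: 1 (+)-catechin
Product: 2 5,7,3',4'-tetra-O-benzyl-(+)-catechin
Conditions: BnBr (4.4 equiv), K2CO3, DMF, 0 °C to rt
Reagents that add atoms: benzyl bromide, BrCc1ccccc1
Why: Williamson etherification in which K2CO3 ionises only the four phenols, so that the 3-OH stays free and C-benzylation of ring A is kept low.

Step 2
Reactants: 2 5,7,3',4'-tetra-O-benzyl-(+)-catechin
Product: 3 3,5,7,3',4'-penta-O-benzyl-(+)-catechin
Conditions: NaH, BnBr, Bu4NI (cat.), THF/DMF, 0 °C to rt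
Reagents that add atoms: benzyl bromide, BrCc1ccccc1
Why: Williamson etherification of the secondary alkoxide, which touches no stereocentre.

Step 3
Reactants: 3 3,5,7,3',4'-penta-O-benzyl-(+)-catechin
Product: 4 8-bromo-3,5,7,3',4'-penta-O-benzylcatechin
Conditions: NBS (1.0 equiv), CH2Cl2, −78 °C to rt
Reagents that add atoms: N-bromosuccinimide, O=C1CCC(=O)N1Br
Why: Electrophilic aromatic bromination, which on benzylated flavan-3-ols goes first to C8 of ring A.

Step 4
Reactants: 4 8-bromo-3,5,7,3',4'-penta-O-benzylcatechin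
Product: 5 8-bromo-6-chloro-3,5,7,3',4'-penta-O-benzylcatechin
Conditions: NCS (1.1 equiv), DMF, rt
Reagents that add atoms: N-chlorosuccinimide, O=C1CCC(=O)N1Cl
Why: Electrophilic aromatic chlorination at C6, the last free position of ring A between two benzyloxy groups; the chlorine is a blocking group that resists lithium exchange at −78 °C and leaves in the last step.

Step 5
Reactants: 5 8-bromo-6-chloro-3,5,7,3',4'-penta-O-benzylcatechin
Product: 8 (6-chloro-3,5,7,3',4'-penta-O-benzylcatechin-8-yl)boronic acid, via aryllithium 6 (not isolated), via lithium borate 7 (not isolated)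
Conditions: n-BuLi, THF, −78 °C; B(OMe)3, −78 °C to rt; 1 M HCl
Reagents that add atoms: trimethyl borate, COB(OC)OC; water, O
Why: Bromine–lithium exchange, which at −78 °C is faster than attack on the aryl chloride or the benzyl ethers, then borylation of the aryllithium and hydrolysis of the borate.

Step 6
Reactants: 9 6-hydroxyindan-1-one
Product: 10 2',3'-dihydrospiro[1,3-dioxolane-2,1'-inden]-6'-ol
Conditions: HOCH2CH2OH, TsOH·H2O (cat.), toluene, reflux, Dean–Stark
Reagents that add atoms: ethylene glycol, OCCO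
Why: Acid-catalysed ketalisation driven by azeotropic removal of water; the ketone has to be masked for the lithiation of step 8.

Step 7
Reactants: 10 2',3'-dihydrospiro[1,3-dioxolane-2,1'-inden]-6'-ol
Product: 11 6'-(methoxymethoxy)-2',3'-dihydrospiro[1,3-dioxolane-2,1'-indene]
Conditions: MOMCl, i-Pr2NEt, CH2Cl2, 0 °C to rt
Reagents that add atoms: chloromethyl methyl ether, COCCl
Why: O-alkylation of the phenol under basic conditions that leave the ketal intact; the MOM ether is the directing group of the next step.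

Step 8
Reactants: 11 6'-(methoxymethoxy)-2',3'-dihydrospiro[1,3-dioxolane-2,1'-indene]
Product: 13 7'-bromo-6'-(methoxymethoxy)-2',3'-dihydrospiro[1,3-dioxolane-2,1'-indene], via aryllithium 12 (not isolated)
Conditions: n-BuLi, TMEDA, THF, −20 to 0 °C; BrCCl2CCl2Br, −78 °C to rt
Reagents that add atoms: 1,2-dibromo-1,1,2,2-tetrachloroethane, BrC(Cl)(Cl)C(Cl)(Cl)Br
Why: Directed ortho-metalation at C7', the position flanked by the MOM ether and the ketal carbon (cooperative direction), then bromination of the aryllithium; it is done at this stage because no benzyl ether, which n-BuLi would lithiate, is present yet.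

Step 9
Reactants: 13 7'-bromo-6'-(methoxymethoxy)-2',3'-dihydrospiro[1,3-dioxolane-2,1'-indene]
Product: 14 7-bromo-6-hydroxyindan-1-one
Conditions: 3 M HCl, THF, 50 °C
Reagents that add atoms: water, O
Why: Acid hydrolysis of the ketal and of the MOM acetal in one operation.

Step 10
Reactants: 14 7-bromo-6-hydroxyindan-1-one
Product: 15 6-(benzyloxy)-7-bromoindan-1-one
Conditions: BnBr, K2CO3, DMF, rt
Reagents that add atoms: benzyl bromide, BrCc1ccccc1
Why: Williamson etherification of the phenol, so that every oxygen protecting group of the route falls in the one final hydrogenolysis.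

Step 11
Reactants: 15 6-(benzyloxy)-7-bromoindan-1-one
Product: 16 6-(benzyloxy)-7-bromo-1H-inden-1-one
Conditions: IBX, 4-methoxypyridine N-oxide, DMSO, rt to 40 °C; used at once
Reagents that add atoms: none
Why: IBX dehydrogenation of a ketone to the enone through its enol, run near room temperature so that the benzyl ether is not oxidised; the indenone is used fresh because indenones dimerise.

Step 12
Reactants: 16 6-(benzyloxy)-7-bromo-1H-inden-1-one; 8 (6-chloro-3,5,7,3',4'-penta-O-benzylcatechin-8-yl)boronic acid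
Product: 17 (3R)-6-(benzyloxy)-7-bromo-3-(6-chloro-3,5,7,3',4'-penta-O-benzylcatechin-8-yl)indan-1-one
Conditions: [RhCl(C2H4)2]2 (2.5 mol%), (S,S)-Ph-bod* (5.5 mol%), KOH (0.2 equiv), 1,4-dioxane/H2O 10:1, 30 °C; 8 (1.5 equiv)
Reagents that add atoms: none
Why: Hayashi–Miyaura asymmetric conjugate addition, in which the aryl group passes from boron to rhodium and adds to C3 of the flat indenone on the face left open by the chiral diene; this sets the new stereocentre as 3R under catalyst control, the distant stereocentres of the catechin unit having little say.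

Step 13
Reactants: 17 (3R)-6-(benzyloxy)-7-bromo-3-(6-chloro-3,5,7,3',4'-penta-O-benzylcatechin-8-yl)indan-1-one
Product: 19 (4R)-7-(benzyloxy)-8-bromo-4-(6-chloro-3,5,7,3',4'-penta-O-benzylcatechin-8-yl)chroman-2-one, via Criegee adduct 18 (not isolated)
Conditions: mCPBA (3 equiv), Na2HPO4, CH2Cl2, 0 °C to rt, dark
Reagents that add atoms: m-chloroperbenzoic acid, O=C(OO)c1cccc(Cl)c1
Why: The peracid adds to the C1 carbonyl to give the Criegee adduct 18, and the aryl carbon C7a, anti-periplanar to the O–O bond, shifts from C1 to oxygen as 3-chlorobenzoate leaves. The closest known reaction is the Baeyer–Villiger oxidation of indan-1-ones to 3,4-dihydrocoumarins. Ring C is not closed by a cyclisation: the five-membered carbocycle is enlarged by one atom through the 1,2-shift, which makes the O1–C8a bond and the six-membered lactone. No stereocentre is formed, and C3 of the indanone becomes C4 of the chromanone unchanged because it takes no part in the migration. The step needs aryl instead of methylene migration, which the higher migratory aptitude of an aryl carbon over a primary alkyl carbon should secure, although the ortho bromine and the meta benzyloxy group lower it somewhat. It also needs the ketone to react before the arenes, for which the buffer holds down acid-catalysed arene hydroxylation and the C6 chlorine leaves ring A of the catechin unit without a free position.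

Step 14
Reactants: 19 (4R)-7-(benzyloxy)-8-bromo-4-(6-chloro-3,5,7,3',4'-penta-O-benzylcatechin-8-yl)chroman-2-one
Product: 21 (3R,4R)-7-(benzyloxy)-8-bromo-3-hydroxy-4-(6-chloro-3,5,7,3',4'-penta-O-benzylcatechin-8-yl)chroman-2-one, via potassium enolate 20 (not isolated)
Conditions: KN(SiMe3)2, THF, −78 °C; 2-(phenylsulfonyl)-3-phenyloxaziridine, −78 °C; AcOH, −78 °C
Reagents that add atoms: 2-(phenylsulfonyl)-3-phenyloxaziridine, O=S(=O)(N1OC1c1ccccc1)c1ccccc1
Why: Davis oxaziridine hydroxylation of the lactone enolate, in which the oxidant approaches C3 on the face opposite to the large aryl group at C4 and so gives the 3,4-trans alcohol (3R), while −78 °C keeps the aryl ester enolate from opening to a ketene.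

Step 15
Reactants: 21 (3R,4R)-7-(benzyloxy)-8-bromo-3-hydroxy-4-(6-chloro-3,5,7,3',4'-penta-O-benzylcatechin-8-yl)chroman-2-one
Product: 22 (3R,4R)-3,7-bis(benzyloxy)-8-bromo-4-(6-chloro-3,5,7,3',4'-penta-O-benzylcatechin-8-yl)chroman-2-one
Conditions: BnBr, Ag2O, 4 Å MS, CH2Cl2, rt, dark
Reagents that add atoms: benzyl bromide, BrCc1ccccc1
Why: Silver oxide-mediated O-benzylation, a non-basic Williamson variant that neither epimerises C3 nor opens the aryl lactone; the ether cannot act as a neighbouring group in step 18.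

Step 16
Reactants: 22 (3R,4R)-3,7-bis(benzyloxy)-8-bromo-4-(6-chloro-3,5,7,3',4'-penta-O-benzylcatechin-8-yl)chroman-2-one
Product: 24 (3R,4R)-3,7-bis(benzyloxy)-8-bromo-4-(6-chloro-3,5,7,3',4'-penta-O-benzylcatechin-8-yl)chroman-2-yl acetate (both C2 anomers), via aluminium hemiacetal 23 (not isolated)
Conditions: i-Bu2AlH, CH2Cl2, −78 °C; pyridine, DMAP, Ac2O, −78 °C to rt
Reagents that add atoms: acetic anhydride, CC(=O)OC(C)=O
Why: Reductive acetylation of a lactone, in which hydride addition stops at the aluminium hemiacetal at −78 °C and this is acetylated in the flask, so that the open hydroxy aldehyde form of the lactol is avoided.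

Step 17
Reactants: 25 4-bromocatechol
Product: 26 4-bromo-1,2-bis(benzyloxy)benzene
Conditions: BnBr, K2CO3, DMF, rt
Reagents that add atoms: benzyl bromide, BrCc1ccccc1
Why: Williamson etherification of both phenols.

Step 18
Reactants: 24 (3R,4R)-3,7-bis(benzyloxy)-8-bromo-4-(6-chloro-3,5,7,3',4'-penta-O-benzylcatechin-8-yl)chroman-2-yl acetate; 26 4-bromo-1,2-bis(benzyloxy)benzene
Product: 29 (2R,3R,4R)-3,7-bis(benzyloxy)-2-[3,4-bis(benzyloxy)phenyl]-8-bromo-4-(6-chloro-3,5,7,3',4'-penta-O-benzylcatechin-8-yl)chroman (2,3-cis-3,4-trans), via aryllithium 27 (not isolated), via arylzinc chloride 28 (not isolated)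
Conditions: 26 (3 equiv), n-BuLi, THF, −78 °C; ZnCl2, −78 to 0 °C; solvent change to CH2Cl2; 24, Me3SiOTf, −78 to −20 °C
Reagents that add atoms: none
Why: Lewis-acid-mediated substitution of a lactol acetate by an organozinc reagent (C-aryl glycosylation type), in which Me3SiOTf ionises the acetate to the cyclic oxocarbenium ion and the arylzinc adds to C2 on the face opposite to the large C4 aryl group, with the 3-benzyloxy group pseudoequatorial (the 1,2-cis preference of oxocarbenium ions that carry an adjacent alkoxy group); this sets C2 as 2R in the 2,3-cis-2,4-trans arrangement.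

Step 19
Reactants: 30 (−)-epicatechin
Product: 31 5,7,3',4'-tetra-O-benzyl-(−)-epicatechin
Conditions: BnBr (4.4 equiv), K2CO3, DMF, 0 °C to rt
Reagents that add atoms: benzyl bromide, BrCc1ccccc1
Why: Williamson etherification of the four phenols only.

Step 20
Reactants: 31 5,7,3',4'-tetra-O-benzyl-(−)-epicatechin
Product: 32 8-bromo-5,7,3',4'-tetra-O-benzylepicatechin
Conditions: NBS (1.0 equiv), CH2Cl2, −78 °C to rt
Reagents that add atoms: N-bromosuccinimide, O=C1CCC(=O)N1Br
Why: Electrophilic aromatic bromination at C8, which caps the most nucleophilic position so that the later C4 cation cannot add to a second molecule of the top unit.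

Step 21
Reactants: 32 8-bromo-5,7,3',4'-tetra-O-benzylepicatechin
Product: 33 8-bromo-4β-(2-ethoxyethoxy)-5,7,3',4'-tetra-O-benzylepicatechin (3,4-trans)
Conditions: DDQ, EtOCH2CH2OH, CH2Cl2, rt
Reagents that add atoms: 2-ethoxyethanol, CCOCCO
Why: DDQ oxidation of the benzylic C4–H to the cation stabilised by ring A, which the alcohol traps on the face opposite to the 3-hydroxyl and 2-aryl groups to give the 3,4-trans ether; this centre is ionised again in step 23.

Step 22
Reactants: 33 8-bromo-4β-(2-ethoxyethoxy)-5,7,3',4'-tetra-O-benzylepicatechin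
Product: 34 8-bromo-4β-(2-ethoxyethoxy)-3,5,7,3',4'-penta-O-benzylepicatechin
Conditions: NaH, BnBr, Bu4NI (cat.), THF/DMF, 0 °C to rt
Reagents that add atoms: benzyl bromide, BrCc1ccccc1
Why: Williamson etherification of the 3-OH, needed because a free hydroxyl would protonate the arylzinc of step 23; the benzylic acetal-type ether is stable to base.

Step 23
Reactants: 29 (2R,3R,4R)-3,7-bis(benzyloxy)-2-[3,4-bis(benzyloxy)phenyl]-8-bromo-4-(6-chloro-3,5,7,3',4'-penta-O-benzylcatechin-8-yl)chroman; 34 8-bromo-4β-(2-ethoxyethoxy)-3,5,7,3',4'-penta-O-benzylepicatechin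
Product: 37 [8-bromo-3,5,7,3',4'-penta-O-benzylepicatechin]-(4β→8)-[3,7,3',4'-tetra-O-benzylepifisetinidol]-(4β→8)-[6-chloro-3,5,7,3',4'-penta-O-benzylcatechin], via flavanyllithium 35 (not isolated), via flavanylzinc chloride 36 (not isolated)
Conditions: 29, t-BuLi (2.0 equiv), THF/toluene, −78 °C; ZnCl2, −78 to 0 °C; CH2Cl2; 34 (1.5 equiv), Me3SiOTf, −78 to −30 °C
Reagents that add atoms: none
Why: Proposed new method: Me3SiOTf ionises the C4 acetal-type ether of 34 to the benzylic cation stabilised by the 5,7-dibenzyloxy ring A, and the C8–Zn carbon of 36, which is ortho to two oxygens, should attack it by ipso substitution faster than any arene C–H and on the face opposite to the 2-aryl and 3-benzyloxy groups, which gives the 3,4-trans (4β) bond; the closest known reactions are the Lewis-acid-mediated C4 arylation of 4-alkoxyflavan-3-ol derivatives by electron-rich arenes (procyanidin couplings, same facial preference) and the addition of organozinc reagents to oxocarbenium ions made from acetals.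

Step 24
Reactants: 37 [8-bromo-3,5,7,3',4'-penta-O-benzylepicatechin]-(4β→8)-[3,7,3',4'-tetra-O-benzylepifisetinidol]-(4β→8)-[6-chloro-3,5,7,3',4'-penta-O-benzylcatechin]
Product: 38 epicatechin-(4β→8)-epifisetinidol-(4β→8)-catechin (CNP0270097.1)
Conditions: H2 (1–4 atm), Pd(OH)2/C, Et3N, THF/MeOH/H2O, rt
Reagents that add atoms: none
Why: Catalytic hydrogenolysis cleaves the fourteen benzyl ethers and reduces the aryl bromide and the aryl chloride in the same operation, Et3N taking up HBr and HCl so that the acid-labile interflavan bonds survive; no stereocentre is touched.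

**Compound list**

1 | (+)-catechin | Oc1cc(O)c2c(c1)O[C@H](c1ccc(O)c(O)c1)[C@@H](O)C2 | starting material
2 | 5,7,3',4'-tetra-O-benzyl-(+)-catechin | O(Cc9ccccc9)c1cc(OCc9ccccc9)c2c(c1)O[C@H](c8ccc(OCc9ccccc9)c(OCc9ccccc9)c8)[C@@H](O)C2 | intermediate
3 | 3,5,7,3',4'-penta-O-benzyl-(+)-catechin | O(Cc9ccccc9)c1cc(OCc9ccccc9)c2c(c1)O[C@H](c8ccc(OCc9ccccc9)c(OCc9ccccc9)c8)[C@@H](OCc9ccccc9)C2 | intermediate
4 | 8-bromo-3,5,7,3',4'-penta-O-benzylcatechin | O(Cc9ccccc9)c1cc(OCc9ccccc9)c2c(c1Br)O[C@H](c8ccc(OCc9ccccc9)c(OCc9ccccc9)c8)[C@@H](OCc9ccccc9)C2 | intermediate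
5 | 8-bromo-6-chloro-3,5,7,3',4'-penta-O-benzylcatechin | O(Cc9ccccc9)c1c(Cl)c(OCc9ccccc9)c2c(c1Br)O[C@H](c8ccc(OCc9ccccc9)c(OCc9ccccc9)c8)[C@@H](OCc9ccccc9)C2 | intermediate
6 | (6-chloro-3,5,7,3',4'-penta-O-benzylcatechin-8-yl)lithium | [Li]c3c(OCc9ccccc9)c(Cl)c(OCc9ccccc9)c4c3O[C@H](c8ccc(OCc9ccccc9)c(OCc9ccccc9)c8)[C@@H](OCc9ccccc9)C4 | intermediate
7 | lithium (6-chloro-3,5,7,3',4'-penta-O-benzylcatechin-8-yl)trimethoxyborate | [Li+].CO[B-](OC)(OC)c3c(OCc9ccccc9)c(Cl)c(OCc9ccccc9)c4c3O[C@H](c8ccc(OCc9ccccc9)c(OCc9ccccc9)c8)[C@@H](OCc9ccccc9)C4 | intermediate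
8 | (6-chloro-3,5,7,3',4'-penta-O-benzylcatechin-8-yl)boronic acid | OB(O)c3c(OCc9ccccc9)c(Cl)c(OCc9ccccc9)c4c3O[C@H](c8ccc(OCc9ccccc9)c(OCc9ccccc9)c8)[C@@H](OCc9ccccc9)C4 | intermediate
9 | 6-hydroxyindan-1-one | O=C1CCc2ccc(O)cc21 | starting material
10 | 2',3'-dihydrospiro[1,3-dioxolane-2,1'-inden]-6'-ol | Oc1ccc2CCC3(OCCO3)c2c1 | intermediate
11 | 6'-(methoxymethoxy)-2',3'-dihydrospiro[1,3-dioxolane-2,1'-indene] | COCOc1ccc2CCC3(OCCO3)c2c1 | intermediate
12 | 7'-lithio-6'-(methoxymethoxy)-2',3'-dihydrospiro[1,3-dioxolane-2,1'-indene] | COCOc1ccc2CCC3(OCCO3)c2c1[Li] | intermediate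
13 | 7'-bromo-6'-(methoxymethoxy)-2',3'-dihydrospiro[1,3-dioxolane-2,1'-indene] | COCOc1ccc2CCC3(OCCO3)c2c1Br | intermediate
14 | 7-bromo-6-hydroxyindan-1-one | O=C1CCc2ccc(O)c(Br)c21 | intermediate
15 | 6-(benzyloxy)-7-bromoindan-1-one | O=C1CCc2ccc(OCc3ccccc3)c(Br)c21 | intermediate
16 | 6-(benzyloxy)-7-bromo-1H-inden-1-one | O=C1C=Cc2ccc(OCc3ccccc3)c(Br)c21 | intermediate
17 | (3R)-6-(benzyloxy)-7-bromo-3-(6-chloro-3,5,7,3',4'-penta-O-benzylcatechin-8-yl)indan-1-one | O=C1C[C@@H](c3c(OCc9ccccc9)c(Cl)c(OCc9ccccc9)c4c3O[C@H](c8ccc(OCc9ccccc9)c(OCc9ccccc9)c8)[C@@H](OCc9ccccc9)C4)c2ccc(OCc9ccccc9)c(Br)c21 | intermediate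
18 | Criegee adduct of 17 (1-hydroxy-1-(3-chlorobenzoylperoxy)indane, C1 unassigned) | OC1(OOC(=O)c5cccc(Cl)c5)C[C@@H](c3c(OCc9ccccc9)c(Cl)c(OCc9ccccc9)c4c3O[C@H](c8ccc(OCc9ccccc9)c(OCc9ccccc9)c8)[C@@H](OCc9ccccc9)C4)c2ccc(OCc9ccccc9)c(Br)c21 | intermediate
19 | (4R)-7-(benzyloxy)-8-bromo-4-(6-chloro-3,5,7,3',4'-penta-O-benzylcatechin-8-yl)chroman-2-one | O=C1C[C@@H](c3c(OCc9ccccc9)c(Cl)c(OCc9ccccc9)c4c3O[C@H](c8ccc(OCc9ccccc9)c(OCc9ccccc9)c8)[C@@H](OCc9ccccc9)C4)c2ccc(OCc9ccccc9)c(Br)c2O1 | intermediate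
20 | potassium enolate of 19 | [K+].[O-]C1=C[C@@H](c3c(OCc9ccccc9)c(Cl)c(OCc9ccccc9)c4c3O[C@H](c8ccc(OCc9ccccc9)c(OCc9ccccc9)c8)[C@@H](OCc9ccccc9)C4)c2ccc(OCc9ccccc9)c(Br)c2O1 | intermediate
21 | (3R,4R)-7-(benzyloxy)-8-bromo-3-hydroxy-4-(6-chloro-3,5,7,3',4'-penta-O-benzylcatechin-8-yl)chroman-2-one (3,4-trans) | O=C1[C@H](O)[C@@H](c3c(OCc9ccccc9)c(Cl)c(OCc9ccccc9)c4c3O[C@H](c8ccc(OCc9ccccc9)c(OCc9ccccc9)c8)[C@@H](OCc9ccccc9)C4)c2ccc(OCc9ccccc9)c(Br)c2O1 | intermediate
22 | (3R,4R)-3,7-bis(benzyloxy)-8-bromo-4-(6-chloro-3,5,7,3',4'-penta-O-benzylcatechin-8-yl)chroman-2-one | O=C1[C@H](OCc9ccccc9)[C@@H](c3c(OCc9ccccc9)c(Cl)c(OCc9ccccc9)c4c3O[C@H](c8ccc(OCc9ccccc9)c(OCc9ccccc9)c8)[C@@H](OCc9ccccc9)C4)c2ccc(OCc9ccccc9)c(Br)c2O1 | intermediate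
23 | diisobutylaluminium hemiacetal of 22 (C2 unassigned) | CC(C)C[Al](CC(C)C)OC1[C@H](OCc9ccccc9)[C@@H](c3c(OCc9ccccc9)c(Cl)c(OCc9ccccc9)c4c3O[C@H](c8ccc(OCc9ccccc9)c(OCc9ccccc9)c8)[C@@H](OCc9ccccc9)C4)c2ccc(OCc9ccccc9)c(Br)c2O1 | intermediate
24 | (3R,4R)-3,7-bis(benzyloxy)-8-bromo-4-(6-chloro-3,5,7,3',4'-penta-O-benzylcatechin-8-yl)chroman-2-yl acetate (both C2 anomers) | CC(=O)OC1[C@H](OCc9ccccc9)[C@@H](c3c(OCc9ccccc9)c(Cl)c(OCc9ccccc9)c4c3O[C@H](c8ccc(OCc9ccccc9)c(OCc9ccccc9)c8)[C@@H](OCc9ccccc9)C4)c2ccc(OCc9ccccc9)c(Br)c2O1 | intermediate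
25 | 4-bromocatechol | Oc1ccc(Br)cc1O | starting material
26 | 4-bromo-1,2-bis(benzyloxy)benzene | Brc1ccc(OCc2ccccc2)c(OCc2ccccc2)c1 | intermediate
27 | [3,4-bis(benzyloxy)phenyl]lithium | [Li]c1ccc(OCc2ccccc2)c(OCc2ccccc2)c1 | intermediate
28 | [3,4-bis(benzyloxy)phenyl]zinc chloride | Cl[Zn]c1ccc(OCc2ccccc2)c(OCc2ccccc2)c1 | intermediate
29 | (2R,3R,4R)-3,7-bis(benzyloxy)-2-[3,4-bis(benzyloxy)phenyl]-8-bromo-4-(6-chloro-3,5,7,3',4'-penta-O-benzylcatechin-8-yl)chroman (2,3-cis-3,4-trans) | Brc1c(OCc9ccccc9)ccc2c1O[C@H](c8ccc(OCc9ccccc9)c(OCc9ccccc9)c8)[C@H](OCc9ccccc9)[C@H]2c3c(OCc9ccccc9)c(Cl)c(OCc9ccccc9)c4c3O[C@H](c8ccc(OCc9ccccc9)c(OCc9ccccc9)c8)[C@@H](OCc9ccccc9)C4 | intermediate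
30 | (−)-epicatechin | Oc1cc(O)c2c(c1)O[C@H](c1ccc(O)c(O)c1)[C@H](O)C2 | starting material
31 | 5,7,3',4'-tetra-O-benzyl-(−)-epicatechin | O(Cc9ccccc9)c1cc(OCc9ccccc9)c2c(c1)O[C@H](c8ccc(OCc9ccccc9)c(OCc9ccccc9)c8)[C@H](O)C2 | intermediate
32 | 8-bromo-5,7,3',4'-tetra-O-benzylepicatechin | O(Cc9ccccc9)c1cc(OCc9ccccc9)c2c(c1Br)O[C@H](c8ccc(OCc9ccccc9)c(OCc9ccccc9)c8)[C@H](O)C2 | intermediate
33 | 8-bromo-4β-(2-ethoxyethoxy)-5,7,3',4'-tetra-O-benzylepicatechin (2,3-cis-3,4-trans) | O(Cc9ccccc9)c1cc(OCc9ccccc9)c2c(c1Br)O[C@H](c8ccc(OCc9ccccc9)c(OCc9ccccc9)c8)[C@H](O)[C@H]2OCCOCC | intermediate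
34 | 8-bromo-4β-(2-ethoxyethoxy)-3,5,7,3',4'-penta-O-benzylepicatechin | O(Cc9ccccc9)c1cc(OCc9ccccc9)c2c(c1Br)O[C@H](c8ccc(OCc9ccccc9)c(OCc9ccccc9)c8)[C@H](OCc9ccccc9)[C@H]2OCCOCC | intermediate
35 | C8-lithio derivative of 29 (lithium in place of bromine) | [Li]c1c(OCc9ccccc9)ccc2c1O[C@H](c8ccc(OCc9ccccc9)c(OCc9ccccc9)c8)[C@H](OCc9ccccc9)[C@H]2c3c(OCc9ccccc9)c(Cl)c(OCc9ccccc9)c4c3O[C@H](c8ccc(OCc9ccccc9)c(OCc9ccccc9)c8)[C@@H](OCc9ccccc9)C4 | intermediate
36 | C8-chlorozincio derivative of 29 (ZnCl in place of bromine) | Cl[Zn]c1c(OCc9ccccc9)ccc2c1O[C@H](c8ccc(OCc9ccccc9)c(OCc9ccccc9)c8)[C@H](OCc9ccccc9)[C@H]2c3c(OCc9ccccc9)c(Cl)c(OCc9ccccc9)c4c3O[C@H](c8ccc(OCc9ccccc9)c(OCc9ccccc9)c8)[C@@H](OCc9ccccc9)C4 | intermediate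
37 | [8-bromo-3,5,7,3',4'-penta-O-benzylepicatechin]-(4β→8)-[3,7,3',4'-tetra-O-benzylepifisetinidol]-(4β→8)-[6-chloro-3,5,7,3',4'-penta-O-benzylcatechin] | O(Cc9ccccc9)c1cc(OCc9ccccc9)c2c(c1Br)O[C@H](c8ccc(OCc9ccccc9)c(OCc9ccccc9)c8)[C@H](OCc9ccccc9)[C@H]2c1c(OCc9ccccc9)ccc2c1O[C@H](c8ccc(OCc9ccccc9)c(OCc9ccccc9)c8)[C@H](OCc9ccccc9)[C@H]2c3c(OCc9ccccc9)c(Cl)c(OCc9ccccc9)c4c3O[C@H](c8ccc(OCc9ccccc9)c(OCc9ccccc9)c8)[C@@H](OCc9ccccc9)C4 | intermediate
38 | epicatechin-(4β→8)-epifisetinidol-(4β→8)-catechin (CNP0270097.1) | Oc1cc(O)c2c(c1)O[C@H](c1ccc(O)c(O)c1)[C@H](O)[C@H]2c1c(O)ccc2c1O[C@H](c1ccc(O)c(O)c1)[C@H](O)[C@H]2c1c(O)cc(O)c2c1O[C@H](c1ccc(O)c(O)c1)[C@@H](O)C2 | target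

**Step count**

Total: 24 steps. Longest linear sequence: 14 steps, from 9 to 38 (steps 6 to 16, 18, 23 and 24).

**Steps most likely to fail**

1. Step 23 (proposed new method). Transfer of the aryl group from zinc to the C4 cation may be slower than loss of a proton from the cation to the flav-3-ene, than silylation or protonation of the hindered arylzinc, or than Friedel–Crafts attack of the cation through C6–H of ring A of the middle unit. The fallback uses known chemistry and sets out from 29. Bromine–lithium exchange (t-BuLi, THF, −78 °C) and a methanol quench give the C8–H flavan 3,7,3',4'-tetra-O-benzylepifisetinidol-(4β→8)-6-chloro-penta-O-benzylcatechin F1. NCS then chlorinates C6 of ring A of the middle unit, the more reactive of its two free positions, to give the 6-chloro flavan F2, in which C8 is the only unsubstituted ring A carbon next to an oxygen. Me3SiOTf-mediated Friedel–Crafts coupling of F2 with 34, the Lewis-acid coupling used to assemble 4→8 procyanidins from halogen-capped partners, gives the protected trimer with a second chlorine F3. Hydrogenolysis under the conditions of step 24 removes that chlorine with the other halogens and comes back to the route at 38.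

2. Step 13 (key step). Addition of the peracid to the conjugated, ortho-substituted ketone may be slow, so that migration of the methylene carbon and oxidation of the benzyloxy arenes gain ground over the aryl shift during the long reaction time. The fallback gives up the ring expansion and sets out from 8. 7-Hydroxycoumarin is brominated ortho to the phenol to 8-bromo-7-hydroxycoumarin F4 and benzylated to 7-(benzyloxy)-8-bromocoumarin F5. Rhodium-catalysed asymmetric conjugate addition of 8 to F5 (Hayashi–Miyaura reaction on a coumarin, same catalyst type as step 12) gives the 4-arylchroman-2-one directly and comes back to the route at 19.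

3. Step 12. Transmetalation and insertion of the aryl group, which carries oxygen substituents at both ortho positions, may be so slow that protodeboronation of 8 and base-induced oligomerisation of the indenone outrun the addition, and the facial selectivity may suffer at the higher temperature then needed. The fallback is a polar route without boron or rhodium and sets out from 5 and 16. Bromine–lithium exchange on 5 and a methanol quench give 6-chloro-3,5,7,3',4'-penta-O-benzylcatechin F6, whose only free nucleophilic position is C8. Sc(OTf)3-catalysed Friedel–Crafts conjugate addition of F6 to 16 gives 17 together with its C3 epimer F7. The two are diastereomers, are separated by chromatography, and the route is rejoined at 17.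

**Further compounds**

F1 | step 23 | 3,7,3',4'-tetra-O-benzylepifisetinidol-(4β→8)-6-chloro-3,5,7,3',4'-penta-O-benzylcatechin (29 with H in place of Br) | c1c(OCc9ccccc9)ccc2c1O[C@H](c8ccc(OCc9ccccc9)c(OCc9ccccc9)c8)[C@H](OCc9ccccc9)[C@H]2c3c(OCc9ccccc9)c(Cl)c(OCc9ccccc9)c4c3O[C@H](c8ccc(OCc9ccccc9)c(OCc9ccccc9)c8)[C@@H](OCc9ccccc9)C4
F2 | step 23 | 6-chloro-3,7,3',4'-tetra-O-benzylepifisetinidol-(4β→8)-6-chloro-3,5,7,3',4'-penta-O-benzylcatechin | c1c(OCc9ccccc9)c(Cl)cc2c1O[C@H](c8ccc(OCc9ccccc9)c(OCc9ccccc9)c8)[C@H](OCc9ccccc9)[C@H]2c3c(OCc9ccccc9)c(Cl)c(OCc9ccccc9)c4c3O[C@H](c8ccc(OCc9ccccc9)c(OCc9ccccc9)c8)[C@@H](OCc9ccccc9)C4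
F3 | step 23 | [8-bromo-3,5,7,3',4'-penta-O-benzylepicatechin]-(4β→8)-[6-chloro-3,7,3',4'-tetra-O-benzylepifisetinidol]-(4β→8)-[6-chloro-3,5,7,3',4'-penta-O-benzylcatechin] | O(Cc9ccccc9)c1cc(OCc9ccccc9)c2c(c1Br)O[C@H](c8ccc(OCc9ccccc9)c(OCc9ccccc9)c8)[C@H](OCc9ccccc9)[C@H]2c1c(OCc9ccccc9)c(Cl)cc2c1O[C@H](c8ccc(OCc9ccccc9)c(OCc9ccccc9)c8)[C@H](OCc9ccccc9)[C@H]2c3c(OCc9ccccc9)c(Cl)c(OCc9ccccc9)c4c3O[C@H](c8ccc(OCc9ccccc9)c(OCc9ccccc9)c8)[C@@H](OCc9ccccc9)C4
F4 | step 13 | 8-bromo-7-hydroxycoumarin | O=C1C=Cc2ccc(O)c(Br)c2O1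
F5 | step 13 | 7-(benzyloxy)-8-bromocoumarin | O=C1C=Cc2ccc(OCc3ccccc3)c(Br)c2O1
F6 | step 12 | 6-chloro-3,5,7,3',4'-penta-O-benzylcatechin | c1c(OCc9ccccc9)c(Cl)c(OCc9ccccc9)c2c1O[C@H](c8ccc(OCc9ccccc9)c(OCc9ccccc9)c8)[C@@H](OCc9ccccc9)C2
F7 | step 12 | (3S)-6-(benzyloxy)-7-bromo-3-(6-chloro-3,5,7,3',4'-penta-O-benzylcatechin-8-yl)indan-1-one (C3 epimer of 17) | O=C1C[C@H](c3c(OCc9ccccc9)c(Cl)c(OCc9ccccc9)c4c3O[C@H](c8ccc(OCc9ccccc9)c(OCc9ccccc9)c8)[C@@H](OCc9ccccc9)C4)c2ccc(OCc9ccccc9)c(Br)c21
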